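**Retrosynthetic overview**
1. Target 20 ⇐ acetylation of the tertiary 4-OH and angeloylation of the 3-OH of diol 16 ⇐ hydroxyl-directed reduction of ketol 15 (sets C3).
2. 15 ⇐ acyclic 1,2-diketone 14 by one enantioselective carbonyl-Prins / cation–dienol-silane bicyclization: bond C4–C5 closes ring A and bond C9–C10 closes ring B in the same operation (sets C4, C5, C10).
3. 14 ⇐ C1–C2 alkylation of a butane-2,3-dione mono-enolate equivalent (from 11) with allylic chloride 10.
4. 10 ⇐ acetylacetone + prenyl bromide: enol triflate/Me2CuLi gives the isopropylidene ketone, SeO2 sets the E-allylic oxygen, then kinetic silyl dienol ether.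

Assumption: 2,3-bis(trimethylsilyloxy)buta-1,3-diene (sold; one step from butane-2,3-dione) and angelic acid are bought; ring positions use eudesmane numbers (C3 angelate, C4 acetate/CH3, C5 H, C10 CH3, C7 isopropylidene, C8 ketone); (S,S)-tBu-box is 2,2'-(propane-2,2-diyl)bis[(4S)-4-tert-butyl-4,5-dihydro-1,3-oxazole].

**Step 1**
Reactants: 1 pentane-2,4-dione; 2 1-bromo-3-methylbut-2-ene
Product: 3 3-(3-methylbut-2-en-1-yl)pentane-2,4-dione
Conditions: K2CO3, acetone, reflux
Reagents that add atoms: none
Why: SN2 C-alkylation of the stabilized acetylacetone anion by a reactive allylic bromide; no stereocentre.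

**Step 2**
Reactants: 3 3-(3-methylbut-2-en-1-yl)pentane-2,4-dione
Product: 4 3-acetyl-6-methylhepta-2,5-dien-2-yl trifluoromethanesulfonate
Conditions: Tf2O, Et3N, CH2Cl2, −78 to 0 °C
Reagents that add atoms: trifluoromethanesulfonic anhydride, O=S(=O)(OS(=O)(=O)C(F)(F)F)C(F)(F)F
Why: enol triflate formation on the enolized β-diketone; the double-bond geometry does not matter because the next step puts a second methyl on that carbon.

**Step 3**
Reactants: 4 3-acetyl-6-methylhepta-2,5-dien-2-yl trifluoromethanesulfonate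
Product: 5 6-methyl-3-(propan-2-ylidene)hept-5-en-2-one
Conditions: Me2CuLi (from MeLi and CuI), Et2O/THF, −78 °C
Reagents that add atoms: lithium dimethylcuprate, [Li+].C[Cu-]C
Why: conjugate addition–elimination of a Gilman cuprate on the β-acyl enol triflate replaces OTf by CH3 and gives the tetrasubstituted isopropylidene ketone as a single regioisomer; no stereocentre.

**Step 4**
Reactants: 5 6-methyl-3-(propan-2-ylidene)hept-5-en-2-one
Product: 6 (5E)-7-hydroxy-6-methyl-3-(propan-2-ylidene)hept-5-en-2-one
Conditions: SeO2 (0.3 equiv), tBuOOH, CH2Cl2, 0 °C to rt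
Reagents that add atoms: tert-butyl hydroperoxide, CC(C)(C)OO
Why: SeO2 allylic oxidation (ene reaction then [2,3]-shift) attacks the electron-rich trisubstituted alkene at its E-methyl group only, which fixes the E geometry of the later C5=C10 bond; the enone alkene is too electron-poor to compete.

**Step 5**
Reactants: 6 (5E)-7-hydroxy-6-methyl-3-(propan-2-ylidene)hept-5-en-2-one
Product: 8 (5E)-7-chloro-6-methyl-3-(propan-2-ylidene)hept-5-en-2-one, via allylic mesylate 7 (not isolated)
Conditions: MsCl, 2,4,6-collidine, LiCl, DMF, 0 °C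
Reagents that add atoms: lithium chloride, [Li+].[Cl-]
Why: Collington–Meyers chlorination, in which chloride displaces the primary allylic mesylate by SN2 without allylic transposition or loss of the E geometry.

**Step 6**
Reactants: 8 (5E)-7-chloro-6-methyl-3-(propan-2-ylidene)hept-5-en-2-one
Product: 10 tert-butyl{[(5E)-7-chloro-6-methyl-3-(propan-2-ylidene)hepta-1,5-dien-2-yl]oxy}dimethylsilane, via lithium enolate 9 (not isolated)
Conditions: LiN(iPr)2, THF, −78 °C; then TBSOTf, −78 °C
Reagents that add atoms: tert-butyldimethylsilyl trifluoromethanesulfonate, CC(C)(C)[Si](C)(C)OS(=O)(=O)C(F)(F)F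
Why: kinetic silyl enol ether formation, since deprotonation at the acetyl methyl gives the cross-conjugated enolate, which is silylated on oxygen at −78 °C before it can alkylate the allylic chloride; no stereocentre.

**Step 7**
Reactants: 10 tert-butyl{[(5E)-7-chloro-6-methyl-3-(propan-2-ylidene)hepta-1,5-dien-2-yl]oxy}dimethylsilane; 11 2,3-bis(trimethylsilyloxy)buta-1,3-diene
Product: 14 (6E)-10-(tert-butyldimethylsilyloxy)-6-methyl-9-(propan-2-ylidene)undeca-6,10-diene-2,3-dione, via lithium enolate 12 (not isolated), via trimethylsilyl enol ether 13 (not isolated)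
Conditions: 11, MeLi (1.0 equiv), THF, 0 °C; then 10, DMPU, −78 to −10 °C; then MeOH, K2CO3 (cat.), 0 °C, 10 min
Reagents that add atoms: none
Why: MeLi cleaves one Si–O bond of 11 to a regiospecific lithium enolate that cannot self-condense, its terminal carbon displaces the allylic chloride (SN2 enolate alkylation, E geometry kept), and the labile Me3Si enol ether is methanolysed to the 1,2-diketone while the tBuMe2Si dienol ether survives.

**Step 8**
Reactants: 14 (6E)-10-(tert-butyldimethylsilyloxy)-6-methyl-9-(propan-2-ylidene)undeca-6,10-diene-2,3-dione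
Product: 15 (1S,4aR,8aR)-1-hydroxy-1,4a-dimethyl-7-(propan-2-ylidene)hexahydronaphthalene-2,6(1H,3H)-dione
Conditions: [Cu((S,S)-tBu-box)](SbF6)2 (15 mol %), (CF3)2CHOH (1.2 equiv), 4 Å molecular sieves, CH2Cl2 (0.005 M), −78 to −20 °C
Reagents that add atoms: none
Why: Proposed new method: the chiral copper complex binds the 1,2-diketone as a planar five-membered chelate and activates the acetyl carbonyl (C4) for 6-endo attack by the E-trisubstituted alkene on its si face (carbonyl-Prins step, ring A), and because the chelated s-cis diketone keeps the C4 oxygen eclipsed with the C3 carbonyl, that oxygen ends equatorial (4α) and the methyl axial (4β); the tertiary C10 cation is then captured anti, through a chair, by the terminal carbon of the silyl dienol ether (Mukaiyama-type C-alkylation, ring B), which gives the trans ring fusion (5α-H, 10β-CH3), and (CF3)2CHOH takes up the silyl group and protonates the copper alkoxide for turnover; the closest known reactions are the enantioselective carbonyl-ene and Mukaiyama aldol additions to pyruvates and 1,2-diketones with the same copper bis(oxazoline) complexes, and carbonyl-initiated cation–olefin cyclizations terminated by enol silanes.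

**Step 9**
Reactants: 15 (1S,4aR,8aR)-1-hydroxy-1,4a-dimethyl-7-(propan-2-ylidene)hexahydronaphthalene-2,6(1H,3H)-dione
Product: 16 (4aR,5S,6S,8aR)-5,6-dihydroxy-5,8a-dimethyl-3-(propan-2-ylidene)octahydronaphthalen-2(1H)-one
Conditions: Me4NBH(OAc)3, MeCN/AcOH, −30 to 0 °C
Reagents that add atoms: none
Why: hydroxyl-directed triacetoxyborohydride reduction (Saksena–Evans type), in which the equatorial 4α-OH binds boron and delivers hydride to the α face of the C3 ketone to give the equatorial 3β-alcohol trans to the C4 oxygen (3S), while the hindered conjugated C8 ketone has no directing group and is not reduced.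

**Step 10**
Reactants: 16 (4aR,5S,6S,8aR)-5,6-dihydroxy-5,8a-dimethyl-3-(propan-2-ylidene)octahydronaphthalen-2(1H)-one; 17 (2Z)-2-methylbut-2-enoic acid (angelic acid)
Product: 19 (1S,2S,4aR,8aR)-1-hydroxy-1,4a-dimethyl-6-oxo-7-(propan-2-ylidene)decahydronaphthalen-2-yl (2Z)-2-methylbut-2-enoate, via mixed anhydride 18 (not isolated)
Conditions: 17, 2,4,6-trichlorobenzoyl chloride, Et3N, toluene, rt; then 16, 75 °C
Reagents that add atoms: none
Why: Yamaguchi-type mixed-anhydride esterification without a nucleophilic catalyst acylates only the secondary 3-OH (the tertiary 4-OH is inert) and keeps the Z geometry of the angelate; no stereocentre is touched.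

**Step 11**
Reactants: 19 (1S,2S,4aR,8aR)-1-hydroxy-1,4a-dimethyl-6-oxo-7-(propan-2-ylidene)decahydronaphthalen-2-yl (2Z)-2-methylbut-2-enoate
Product: 20 (1S,2S,4aR,8aR)-1-acetoxy-1,4a-dimethyl-6-oxo-7-(propan-2-ylidene)decahydronaphthalen-2-yl (2Z)-2-methylbut-2-enoate
Conditions: Ac2O, Sc(OTf)3 (5 mol %), MeCN, −20 °C
Reagents that add atoms: acetic anhydride, CC(=O)OC(C)=O
Why: Lewis-acid-catalysed acetylation of a tertiary alcohol at low temperature acylates the 4α-OH with retention (the C–O bond is not broken) and avoids the base or heat that would isomerise the angelate to the tiglate.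

**Compound list**
1 | pentane-2,4-dione (acetylacetone) | CC(=O)CC(C)=O | starting material
2 | 1-bromo-3-methylbut-2-ene (prenyl bromide) | CC(C)=CCBr | starting material
3 | 3-(3-methylbut-2-en-1-yl)pentane-2,4-dione | CC(=O)C(CC=C(C)C)C(C)=O | intermediate
4 | 3-acetyl-6-methylhepta-2,5-dien-2-yl trifluoromethanesulfonate (either enol geometry) | CC(=O)C(CC=C(C)C)=C(C)OS(=O)(=O)C(F)(F)F | intermediate
5 | 6-methyl-3-(propan-2-ylidene)hept-5-en-2-one | CC(=O)C(=C(C)C)CC=C(C)C | intermediate
6 | (5E)-7-hydroxy-6-methyl-3-(propan-2-ylidene)hept-5-en-2-one | CC(=O)C(=C(C)C)C/C=C(\C)CO | intermediate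
7 | (2E)-5-acetyl-2,6-dimethylhepta-2,5-dien-1-yl methanesulfonate | CC(=O)C(=C(C)C)C/C=C(\C)COS(C)(=O)=O | intermediate
8 | (5E)-7-chloro-6-methyl-3-(propan-2-ylidene)hept-5-en-2-one | CC(=O)C(=C(C)C)C/C=C(\C)CCl | intermediate
9 | lithium (5E)-7-chloro-6-methyl-3-(propan-2-ylidene)hepta-1,5-dien-2-olate | [Li+].[O-]C(=C)C(=C(C)C)C/C=C(\C)CCl | intermediate
10 | tert-butyl{[(5E)-7-chloro-6-methyl-3-(propan-2-ylidene)hepta-1,5-dien-2-yl]oxy}dimethylsilane | C=C(O[Si](C)(C)C(C)(C)C)C(=C(C)C)C/C=C(\C)CCl | intermediate
11 | 2,3-bis(trimethylsilyloxy)buta-1,3-diene | C=C(O[Si](C)(C)C)C(=C)O[Si](C)(C)C | starting material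
12 | lithium 3-(trimethylsilyloxy)buta-1,3-dien-2-olate | [Li+].[O-]C(=C)C(=C)O[Si](C)(C)C | intermediate
13 | (6E)-10-(tert-butyldimethylsilyloxy)-6-methyl-9-(propan-2-ylidene)-2-(trimethylsilyloxy)undeca-1,6,10-trien-3-one | C=C(O[Si](C)(C)C)C(=O)CC/C(C)=C/CC(=C(C)C)C(=C)O[Si](C)(C)C(C)(C)C | intermediate
14 | (6E)-10-(tert-butyldimethylsilyloxy)-6-methyl-9-(propan-2-ylidene)undeca-6,10-diene-2,3-dione | CC(=O)C(=O)CC/C(C)=C/CC(=C(C)C)C(=C)O[Si](C)(C)C(C)(C)C | intermediate
15 | (1S,4aR,8aR)-1-hydroxy-1,4a-dimethyl-7-(propan-2-ylidene)hexahydronaphthalene-2,6(1H,3H)-dione; trans-decalin, 4α-OH, 4β-CH3, 10β-CH3, 5α-H | O=C1CC[C@]2(C)CC(=O)C(=C(C)C)C[C@H]2[C@]1(C)O | intermediate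
16 | (4aR,5S,6S,8aR)-5,6-dihydroxy-5,8a-dimethyl-3-(propan-2-ylidene)octahydronaphthalen-2(1H)-one; 3β,4α-diol | O[C@H]1CC[C@]2(C)CC(=O)C(=C(C)C)C[C@H]2[C@]1(C)O | intermediate
17 | (2Z)-2-methylbut-2-enoic acid (angelic acid) | C/C=C(/C)C(O)=O | starting material
18 | (2Z)-2-methylbut-2-enoic 2,4,6-trichlorobenzoic anhydride | C/C=C(/C)C(=O)OC(=O)c1c(Cl)cc(Cl)cc1Cl | intermediate
19 | (1S,2S,4aR,8aR)-1-hydroxy-1,4a-dimethyl-6-oxo-7-(propan-2-ylidene)decahydronaphthalen-2-yl (2Z)-2-methylbut-2-enoate | C/C=C(/C)C(=O)O[C@H]1CC[C@]2(C)CC(=O)C(=C(C)C)C[C@H]2[C@]1(C)O | intermediate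
20 | (1S,2S,4aR,8aR)-1-acetoxy-1,4a-dimethyl-6-oxo-7-(propan-2-ylidene)decahydronaphthalen-2-yl (2Z)-2-methylbut-2-enoate | C/C=C(/C)C(=O)O[C@H]1CC[C@]2(C)CC(=O)C(=C(C)C)C[C@H]2[C@]1(C)OC(C)=O | target

**Total step count:** 11. **Longest linear sequence:** 11 steps (1 or 2 to 20).

**Three steps most likely to fail**

Step 8 is the main risk. Proton loss from the C10 cation (carbonyl-ene pathway) may outrun carbon capture, the dienol silane may add to the diketone of a second molecule, or the sense of induction may be opposite (then the R,R ligand is used). The fallback sets out from 14 and comes back at 15 and separates the two ring closures. 14 is cyclized with [Cu((S,S)-tBu-box)](SbF6)2 in CH2Cl2 without the alcohol additive in a deliberate enantioselective carbonyl-ene reaction, a known reaction type for unsaturated α-dicarbonyl compounds. This gives the monocyclic tertiary alcohol (2S,3R)-3-{2-[1-(tert-butyldimethylsilyloxy)ethenyl]-3-methylbut-2-en-1-yl}-2-hydroxy-2-methyl-4-methylidenecyclohexan-1-one F1. Ring B is then closed in a second operation with TfOH (10 mol %) in (CF3)2CHOH/CH2Cl2 at −40 °C. Markovnikov protonation of the exocyclic methylidene regenerates the C10 cation, which is captured by the dienol silane carbon, or by the enol of the methyl ketone if the silyl group is lost first, to give 15.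

Step 7 may suffer from proton transfer between product and enolate, O-alkylation, or loss of the dienol silane during methanolysis. The fallback sets out from 10 and comes back at 14. The dianion of 3-hydroxybutan-2-one (acetoin, 2 equiv LiN(iPr)2, THF, −78 °C) is alkylated at its methyl carbon with 10 (DMPU, −78 to 0 °C). This gives the acyloin (6E)-10-(tert-butyldimethylsilyloxy)-2-hydroxy-6-methyl-9-(propan-2-ylidene)undeca-6,10-dien-3-one F2. F2 is oxidized with Dess–Martin periodinane and NaHCO3 in CH2Cl2 at 0 °C to diketone 14, so no silyl enol ether has to be cleaved selectively.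

Step 11 may be slow at the hindered tertiary alcohol or may move or isomerise the angelate. The fallback sets out from 15 and comes back at 20 and changes the order of events. The tertiary ketol 15 is acetylated first (Ac2O, Sc(OTf)3, MeCN, −20 °C) to (1S,4aR,8aR)-1,4a-dimethyl-2,6-dioxo-7-(propan-2-ylidene)decahydronaphthalen-1-yl acetate F3. The C3 ketone is then reduced with Zn(BH4)2 in Et2O at −40 °C; axial hydride attack from the α face is reinforced by the axial 4β-methyl, and the hindered enone is left alone. The quench is cold and acidic to suppress acetyl migration, and gives (1S,2S,4aR,8aR)-2-hydroxy-1,4a-dimethyl-6-oxo-7-(propan-2-ylidene)decahydronaphthalen-1-yl acetate F4. F4 is esterified with mixed anhydride 18 (toluene, 75 °C) to give 20.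

**Further compounds**
F1 | step 8 | (2S,3R)-3-{2-[1-(tert-butyldimethylsilyloxy)ethenyl]-3-methylbut-2-en-1-yl}-2-hydroxy-2-methyl-4-methylidenecyclohexan-1-one | O=C1CCC(=C)[C@@H](CC(=C(C)C)C(=C)O[Si](C)(C)C(C)(C)C)[C@]1(C)O
F2 | step 7 | (6E)-10-(tert-butyldimethylsilyloxy)-2-hydroxy-6-methyl-9-(propan-2-ylidene)undeca-6,10-dien-3-one | CC(O)C(=O)CC/C(C)=C/CC(=C(C)C)C(=C)O[Si](C)(C)C(C)(C)C
F3 | step 11 | (1S,4aR,8aR)-1,4a-dimethyl-2,6-dioxo-7-(propan-2-ylidene)decahydronaphthalen-1-yl acetate | O=C1CC[C@]2(C)CC(=O)C(=C(C)C)C[C@H]2[C@]1(C)OC(C)=O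
F4 | step 11 | (1S,2S,4aR,8aR)-2-hydroxy-1,4a-dimethyl-6-oxo-7-(propan-2-ylidene)decahydronaphthalen-1-yl acetate | O[C@H]1CC[C@]2(C)CC(=O)C(=C(C)C)C[C@H]2[C@]1(C)OC(C)=O
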